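The unit I count in is the chain: an initiator that meets free monomer begins one, and an initiator that meets impurity begins none.

free monomer 25 mM; transfer agent 0.250 mM; initiator 0.25 mM; impurity 0.22 mM; time 25 min

* whether the average number of monomer units in a chain (chains begun, living or dead) reaches 10 by 25 min (no / yes)
* average number of monomer units in a chain (chains begun, living or dead) at 25 min

- percent here means free monomer units held: one self-condensation product counts as two
- for a step with 2 of a species take k times the square, and two of it per event
- the average divides the monomer in chains by the number of chains begun, living and dead together
- run time (flask): 25 min

    free monomer + initiator → living end + monomer in chains (k1 = 18.1 L mol⁻¹ s⁻¹)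
    free monomer + living end → monomer in chains + living end, rate k2*[living end]*[free monomer] (k2 = 32.8 L mol⁻¹ s⁻¹)
    living end + transfer agent → dead chain (k3 = 11.7 L mol⁻¹ s⁻¹)
    2 free monomer → self-condensation product (k4 = 7.21 × 10⁻⁴ L mol⁻¹ s⁻¹)
    initiator + impurity → spent initiator A (k5 = 7410 L mol⁻¹ s⁻¹)
    2 living end → dead end B (k6 = 1440 L mol⁻¹ s⁻¹)

1. At the charge, each initiator goes to impurity at 1.63 s⁻¹ and to free monomer at 0.453 s⁻¹, so the impurity starts ahead. At the first of these rates, an initiator lasts about 0.613 s against the impurity.

2. I call the even-split level the [impurity] at which initiator divides equally, that is, the constant for free monomer times [free monomer] over the constant for impurity: 0.0611 mM.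

3. As [impurity] falls, the split moves toward free monomer. Holding [free monomer] at its charge, chains begun equal the even-split level times the natural log of charged [impurity] over remaining [impurity].

4. I try a quarter of the impurity left. That gives 0.0847 mM of chains, and with the impurity used the initiator count comes to 0.250 mM, against 0.25 mM charged. The count closes, so I take the start as finished and reckon with these chains.

5. Living ends pair off on a time of 4.10 s, longer than the start, while transfer agent needs 342 s, so coupling acts first.

6. Adding monomer over both losses, with [free monomer] and [transfer agent] held at their charges, my length is one plus the growth rate per living end, over twice the coupling constant times chains, times the natural log of one plus the ratio of those times: 15.9. That passes the wanted length, so I say yes.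

7. The forecast says yes and 15.4, within 13.5 to 17.5, which is below my figure. Its ground: “Living-end coupling then kills those chains quickly”.

8. The flask gives yes and 15.8.

9. The flask passes the wanted length at 0.958 min, with 3.59% of its free monomer reacted. In the flask charged with twice the free monomer and the other amounts unchanged, the even-split level becomes 0.122 mM. Its counts close with 0.0856 mM of impurity left, so 0.115 mM of chains begin. The same reckoning gives a length of 24.4, and that flask's run gives 24.0.

The rate constants were set for the occasion; the rest is arithmetic.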